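The earlier runs and the new flask were generated by integration for an exercise; scatter was added.

No reading can show me 3.0 min from a run that stops at 40.0 s, so I look in Friday's run for something that stays put.

common to all: starting material 0.0050 M

| charge | first nucleophile | solid second nucleophile | temperature | remark | time |
|---|---|---|---|---|---|
| Friday's | 6 mM | 1.8 mM | −5 °C | run made earlier |  |
| autumn | 6.00 mM | 3.50 mM | −5 °C |  | 3.0 min |
| spring | 6.00 mM | 3.50 mM | 25 °C |  | 3.0 min |
| winter | 6.00 mM | 3.50 mM | 10 °C |  | 3.0 min |

- Friday's (time / s: target / %): 10.0: 6.6; 15.0: 11.3; 20.0: 15.6; 30.0: 22.4; 40.0: 28.3

(standard deviation of a reading: 0.3 percentage points)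

1. the flask that comes out highest in amount of target, in percent of the starting material charged, or "all alike" when all lie within 1.5 percentage points (autumn / spring / winter / all alike)
2. target at the end, in percent of the starting material charged, autumn
3. target at the end, in percent of the starting material charged, spring
4. target at the end, in percent of the starting material charged, winter

Suppose the starting material decays first-order and the intermediate, once made, goes on to target quickly. Its concentration then stays low and nearly constant, the first step is the rate-limiting step, and the fraction not yet target falls exponentially. So I divide ln(1/(1 − target fraction)) by time, row by row.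

The first row gives 0.00683 s⁻¹. The second gives 0.00799 s⁻¹, higher, as a lag while the intermediate fills up would look. The next rows read 0.00848 s⁻¹ and 0.00845 s⁻¹, and the number has stopped climbing.

The last row reads 0.00832 s⁻¹, and this reading I carry: the clock constant κ, the apparent first-order constant with which starting material becomes target at −5 °C. Its inverse is a time constant of 120 s.

Autumn has Friday's temperature but 3.50 mM of solid against 1.8 mM, and I assume the solid leaves κ alone. Then 3.0 min is 1.50 time constants, so my reckoning for autumn is 77.6% target with 22.4% of the starting material left. For the warmer flasks κ gives me no number, since Friday's run was made at one temperature.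

The forecast puts autumn highest, with 47% there, 40% in spring and 44% in winter. Its ground is: “The final yield therefore depends on partitioning of the intermediate, not on time.” Its autumn figure differs from mine.

The flasks give winter highest: autumn 72.9%, spring 77.5%, winter 83.5%.

    starting material → intermediate (k = 0.190 s⁻¹, Ea = 66.0 kJ mol⁻¹)
    first nucleophile + intermediate → target (k = 610 M⁻¹ s⁻¹, Ea = 41.0 kJ mol⁻¹)
    second nucleophile + intermediate → other capture product (k = 33.0 M⁻¹ s⁻¹, Ea = 37.0 kJ mol⁻¹)
    intermediate → solvolysis product (k = 0.640 s⁻¹, Ea = 66.0 kJ mol⁻¹)
    solid second nucleophile ⇌ second nucleophile, rate k5*(cs5 - [second nucleophile]) while solid is left; crystals form when [second nucleophile] > cs5 (solubility = 2.90 mM, k = 0.0250 s⁻¹)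
    intermediate → side product (k = 0.00520 s⁻¹, Ea = 87.0 kJ mol⁻¹)
    (constants at 25 °C)

Autumn's own clock constant comes to 0.00725 s⁻¹, below κ, and my figure stands 4.7 percentage points above the flask. Autumn holds 18% of its starting material at 3.00 min, less than the 22.4% of my reckoning, and its target reaches 87.2% at 30.0 min. In winter the first step has done half of its turnover up to 3.0 min by 0.249 min, 0.024% of the starting material remains at 3.00 min, and target stands at 83.5% at 30.0 min.

For a repeat of winter at −15 °C, I move κ with the first step's 66.0 kJ mol⁻¹ to 0.00264 s⁻¹, which over 3.0 min gives 37.8% target. The computed flask gives 38.7%, with 57.5% of the starting material left.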